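Hold the target made against the second substrate charged before asking what that substrate does.

common to all: starting material 0.10 M

| charge | second substrate | coupling partner | free catalyst | remark |
|---|---|---|---|---|
| north-east | 0.050 M | 0.10 M | 1.2 mM | run made earlier |
| south-west | 0.050 M | 0.10 M | 5 mM | run made earlier |
| flask | 0.0500 M | 0.100 M | 2.5 mM |  |

| run | time / min | target / % |
|---|---|---|
| north-east | 8.00 | 3.5 |
| north-east | 15.0 | 4.2 |
| north-east | 25.0 | 6.0 |
| north-east | 50.0 | 10.3 |
| north-east | 90.0 | 16.7 |
| south-west | 8.00 | 9.3 |
| south-west | 15.0 | 14.4 |
| south-west | 25.0 | 22.7 |
| south-west | 50.0 | 37.1 |
| south-west | 90.0 | 52.7 |

(readings scatter by 0.5 percentage points)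

- apparent order in second substrate when 50% of the starting material are converted (percent change of the rate of making target for one percent more second substrate charged)

- no earlier run changes the charge of second substrate; that part of a forecast is a guess

At 90.0 min the south-west run read 52.7% target, which is 1.05 moles of target per mole of second substrate charged; I called this the turnover per charge.

Two extreme versions can be done in the head. In the first, each target uses up one second substrate, which is then the limiting reagent, charged at half the starting material. The turnover per charge stops at one there, and I took the order as plus one. In the second, second substrate makes no target and merely binds free catalyst: weak binding gives order zero, and binding so strong that free catalyst is a small remainder gives order minus one. The south-west reading stood 2.7 percentage points above the first version's ceiling, against a scatter of 0.5 points, so I dropped that version. No run had varied the second substrate, so the rest was a guess. I committed to a negative order for the flask, somewhere between zero and minus one.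

The forecast differed from me in sign, at 0.3: “Its order is therefore probably small and positive, though this is largely a guess”.

The flask gave −0.44.

    starting material + free catalyst ⇌ catalyst intermediate A (K = 91.0 /M, k = 0.0597 /M/s)
    coupling partner + catalyst intermediate A → free catalyst + target (k = 0.362 /M/s)
    second substrate + free catalyst ⇌ catalyst intermediate B (K = 27.0 /M, k = 0.0521 /M/s)
    coupling partner + catalyst intermediate B → free catalyst + second product (k = 0.0264 /M/s)
    free catalyst ⇌ dormant form (K = 21.0, k = 9.11 × 10⁻⁵ /s)

By 15.0 h the flask's turnover per charge had reached 1.55, above the south-west reading of 1.05 at 90.0 min, with second substrate at 64.7% of its charge. In the flask, second substrate competed for free catalyst, with catalyst intermediate B holding 20.6% of the catalyst at 3.11 h. The falling back of catalyst intermediate B to second substrate and free catalyst softens the flask's order in part: the simulated run without it gives −1.2, against the actual −0.44.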